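**Retrosynthetic overview**
- The (2S) centre at C-2 is bought with (2S)-steppogenin, which already carries rings A, B and C and all four oxygens; only a prenyl group and a 2,2-dimethylpyran ring (ring D) are added to ring B.
- Last disconnection: the two aryl silyl ethers at O-7 and O-2'.
- Ring D: oxa-6π electrocyclisation of an ortho-quinone methide, which arises from a 4'-O-(1,1-dimethylpropargyl) ether by [3,3] Claisen shift to C-3' and a [1,5]-H shift; C-5' is blocked beforehand.
- C-5' prenyl: aromatic Claisen ([3,3]) rearrangement of a 4'-O-(1,1-dimethylallyl) ether, steered away from C-3' by a bulky 2'-O-silyl group.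
- Ring order: rings A, C and B purchased, then prenyl on ring B, then ring D last.

Assumption: (2S)-steppogenin (natural 2',4',5,7-tetrahydroxyflavanone), tert-butyl 2-methylbut-3-en-2-yl carbonate and 3-chloro-3-methylbut-1-yne are taken as catalogue compounds.

**Route**

Step 1
Reactants: 1 (2S)-steppogenin; 2 chlorotriisopropylsilane
Product: 3 (2S)-7-O-triisopropylsilylsteppogenin
Conditions: TIPSCl (1.05 equiv), imidazole (2.2 equiv), DMF, −20 to 0 °C
Reagents that add atoms: chlorotriisopropylsilane, CC(C)[Si](Cl)(C(C)C)C(C)C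
Why: Selective O-silylation, because the 7-OH (para to the C-4 carbonyl) is by far the most acidic phenol, the 5-OH is hydrogen-bonded to C=O and the 2'-OH is hindered; C-2 is not touched.

Step 2
Reactants: 3 (2S)-7-O-triisopropylsilylsteppogenin; 4 tert-butyl 2-methylbut-3-en-2-yl carbonate
Product: 5 (2S)-4'-O-(2-methylbut-3-en-2-yl)-7-O-triisopropylsilylsteppogenin
Conditions: Pd(PPh3)4 (3 mol %), THF, 0 °C
Reagents that add atoms: tert-butyl 2-methylbut-3-en-2-yl carbonate, C=CC(C)(C)OC(=O)OC(C)(C)C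
Why: Tsuji–Trost O-allylation, in which zerovalent palladium ionises the tertiary carbonate and the phenoxide formed by the released tert-butoxide attacks the more substituted allyl terminus under kinetic control; the unhindered 4'-OH reacts before the ortho-substituted 2'-OH and the chelated 5-OH.

Step 3
Reactants: 5 (2S)-4'-O-(2-methylbut-3-en-2-yl)-7-O-triisopropylsilylsteppogenin; 6 tert-butylchlorodimethylsilane
Product: 7 (2S)-2'-O-tert-butyldimethylsilyl-4'-O-(2-methylbut-3-en-2-yl)-7-O-triisopropylsilylsteppogenin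
Conditions: TBSCl (1.5 equiv), imidazole (3 equiv), DMF, rt
Reagents that add atoms: tert-butylchlorodimethylsilane, CC(C)(C)[Si](C)(C)Cl
Why: Silyl ether formation at the only remaining unchelated phenol; the 2'-OTBS group later shields C-3' and prevents any reaction at O-2'.

Step 4
Reactants: 7 (2S)-2'-O-tert-butyldimethylsilyl-4'-O-(2-methylbut-3-en-2-yl)-7-O-triisopropylsilylsteppogenin
Product: 9 (2S)-2'-O-tert-butyldimethylsilyl-5'-prenyl-7-O-triisopropylsilylsteppogenin, via ortho-dienone 8 (not isolated)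
Conditions: PhMe, 110 °C
Reagents that add atoms: none
Why: Aromatic Claisen ([3,3]-sigmatropic) rearrangement of the tertiary allyl aryl ether puts a normal prenyl group on C-5', the ortho carbon that lies away from the meta silyloxy donor and is not flanked by OTBS, and dienone 8 tautomerises to the 4'-phenol; the minor C-3' isomer is removed by chromatography and no stereocentre is formed or disturbed.

Step 5
Reactants: 9 (2S)-2'-O-tert-butyldimethylsilyl-5'-prenyl-7-O-triisopropylsilylsteppogenin; 10 3-chloro-3-methylbut-1-yne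
Product: 11 (2S)-2'-O-tert-butyldimethylsilyl-4'-O-(2-methylbut-3-yn-2-yl)-5'-prenyl-7-O-triisopropylsilylsteppogenin
Conditions: CuCl2·2H2O (1 mol %), DBU (1.3 equiv), MeCN, −10 to 0 °C
Reagents that add atoms: 3-chloro-3-methylbut-1-yne, CC(C)(Cl)C#C
Why: Copper-catalysed propargylic etherification (through a copper acetylide/allenylidene) makes the tertiary aryl propargyl ether at the only free unchelated phenol, and the low temperature and short time keep ring C closed.

Step 6
Reactants: 11 (2S)-2'-O-tert-butyldimethylsilyl-4'-O-(2-methylbut-3-yn-2-yl)-5'-prenyl-7-O-triisopropylsilylsteppogenin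
Product: 15 2'-O-tert-butyldimethylsilyl-7-O-triisopropylsilyl derivative of the target, via allenyl dienone 12 (not isolated), via ortho-allenylphenol 13 (not isolated), via ortho-quinone methide 14 (not isolated)
Conditions: o-xylene, 140 °C
Reagents that add atoms: none
Why: Propargyl Claisen [3,3] rearrangement can only end productively at C-3' because C-5' carries the prenyl group, and enolisation, a [1,5]-H shift and oxa-6π electrocyclisation then close the 2,2-dimethyl-2H-pyran ring on O-4' under neutral conditions that leave C-2 alone.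

Step 7
Reactants: 15 2'-O-tert-butyldimethylsilyl-7-O-triisopropylsilyl derivative of the target
Product: 16 target
Conditions: Bu4NF/AcOH (1:1, 3 equiv), THF, 0 °C to rt
Reagents that add atoms: none
Why: Fluoride-induced cleavage of both aryl silyl ethers, with acetic acid keeping the freed 2'- and 7-phenols protonated so that the flavanone does not open and the (2S) centre is retained.

**Compound list**

1 | (2S)-steppogenin, (2S)-2-(2,4-dihydroxyphenyl)-5,7-dihydroxychroman-4-one | Oc1ccc([C@@H]2CC(=O)c3c(O)cc(O)cc3O2)c(O)c1 | starting material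
2 | chlorotriisopropylsilane (TIPSCl) | CC(C)[Si](Cl)(C(C)C)C(C)C | starting material
3 | (2S)-2-(2,4-dihydroxyphenyl)-5-hydroxy-7-(triisopropylsilyloxy)chroman-4-one | Oc1ccc([C@@H]2CC(=O)c3c(O)cc(O[Si](C(C)C)(C(C)C)C(C)C)cc3O2)c(O)c1 | intermediate
4 | tert-butyl 2-methylbut-3-en-2-yl carbonate | C=CC(C)(C)OC(=O)OC(C)(C)C | starting material
5 | (2S)-5-hydroxy-2-[2-hydroxy-4-(2-methylbut-3-en-2-yloxy)phenyl]-7-(triisopropylsilyloxy)chroman-4-one | C=CC(C)(C)Oc1ccc([C@@H]2CC(=O)c3c(O)cc(O[Si](C(C)C)(C(C)C)C(C)C)cc3O2)c(O)c1 | intermediate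
6 | tert-butylchlorodimethylsilane (TBSCl) | CC(C)(C)[Si](C)(C)Cl | starting material
7 | (2S)-2-[2-(tert-butyldimethylsilyloxy)-4-(2-methylbut-3-en-2-yloxy)phenyl]-5-hydroxy-7-(triisopropylsilyloxy)chroman-4-one | C=CC(C)(C)Oc1ccc([C@@H]2CC(=O)c3c(O)cc(O[Si](C(C)C)(C(C)C)C(C)C)cc3O2)c(O[Si](C)(C)C(C)(C)C)c1 | intermediate
8 | ortho-dienone: cyclohexa-2,4-dienone tautomer of 9 with prenyl and H on C-5' and the carbonyl at C-4' | CC(C)=CCC1C=C([C@@H]2CC(=O)c3c(O)cc(O[Si](C(C)C)(C(C)C)C(C)C)cc3O2)C(O[Si](C)(C)C(C)(C)C)=CC1=O | intermediate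
9 | (2S)-2-[2-(tert-butyldimethylsilyloxy)-4-hydroxy-5-(3-methylbut-2-enyl)phenyl]-5-hydroxy-7-(triisopropylsilyloxy)chroman-4-one | CC(C)=CCc1cc([C@@H]2CC(=O)c3c(O)cc(O[Si](C(C)C)(C(C)C)C(C)C)cc3O2)c(O[Si](C)(C)C(C)(C)C)cc1O | intermediate
10 | 3-chloro-3-methylbut-1-yne | CC(C)(Cl)C#C | starting material
11 | (2S)-2-[2-(tert-butyldimethylsilyloxy)-4-(2-methylbut-3-yn-2-yloxy)-5-(3-methylbut-2-enyl)phenyl]-5-hydroxy-7-(triisopropylsilyloxy)chroman-4-one | C#CC(C)(C)Oc1cc(O[Si](C)(C)C(C)(C)C)c([C@@H]2CC(=O)c3c(O)cc(O[Si](C(C)C)(C(C)C)C(C)C)cc3O2)cc1CC=C(C)C | intermediate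
12 | allenyl dienone: C-3' carries H and a 3-methylbuta-1,2-dienyl group, carbonyl at C-4' | CC(C)=C=CC1C(=O)C(CC=C(C)C)=CC([C@@H]2CC(=O)c3c(O)cc(O[Si](C(C)C)(C(C)C)C(C)C)cc3O2)=C1O[Si](C)(C)C(C)(C)C | intermediate
13 | ortho-allenylphenol: 3'-(3-methylbuta-1,2-dienyl)-4'-hydroxy tautomer of 12 | CC(C)=C=Cc1c(O)c(CC=C(C)C)cc([C@@H]2CC(=O)c3c(O)cc(O[Si](C(C)C)(C(C)C)C(C)C)cc3O2)c1O[Si](C)(C)C(C)(C)C | intermediate
14 | ortho-quinone methide: exocyclic C-3'=CH–CH=CMe2, carbonyl at C-4' | CC(C)=CC=C1C(=O)C(CC=C(C)C)=CC([C@@H]2CC(=O)c3c(O)cc(O[Si](C(C)C)(C(C)C)C(C)C)cc3O2)=C1O[Si](C)(C)C(C)(C)C | intermediate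
15 | (2S)-2-[5-(tert-butyldimethylsilyloxy)-2,2-dimethyl-8-(3-methylbut-2-enyl)-2H-chromen-6-yl]-5-hydroxy-7-(triisopropylsilyloxy)chroman-4-one | CC(C)=CCc1cc([C@@H]2CC(=O)c3c(O)cc(O[Si](C(C)C)(C(C)C)C(C)C)cc3O2)c(O[Si](C)(C)C(C)(C)C)c2c1OC(C)(C)C=C2 | intermediate
16 | (2S)-5,7-dihydroxy-2-[5-hydroxy-2,2-dimethyl-8-(3-methylbut-2-enyl)-2H-chromen-6-yl]chroman-4-one | CC(C)=CCc1cc([C@@H]2CC(=O)c3c(O)cc(O)cc3O2)c(O)c2c1OC(C)(C)C=C2 | target

**Step count**

Total steps: 7. Longest linear sequence: 7 steps (1 to 16). Enantiomeric purity should be checked by chiral HPLC after steps 2, 5 and 7, since the 2'- and 4'-phenoxides of a flavanone can open ring C.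

**Steps most likely to fail**

Step 2 (reverse O-prenylation at O-4'). The risks are alkylation at O-2', C-allylation of the resorcinol ring, or formation of the linear prenyl ether. The fallback sets out from 3. Copper-catalysed etherification with 10 (CuCl2·2H2O, DBU, MeCN, 0 °C) gives the 4'-O-(2-methylbut-3-yn-2-yl) ether F1. Its bulky allenylidene electrophile is more selective for the unhindered phenol and cannot give a linear isomer. Semi-hydrogenation of the alkyne (H2, Pd/CaCO3 poisoned with Pb(OAc)2, quinoline, EtOAc) then comes back to the route at 5.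

Step 4 (Claisen rearrangement to C-5'). The risks are migration to C-3' and thermal loss of isoprene from the tertiary ether. The fallback sets out from 3 and replaces the concerted [3,3] shift of a tertiary ether by a surface-mediated [1,3] shift of a primary one. Mitsunobu etherification with 3-methylbut-2-en-1-ol (PPh3, DIAD, THF, 0 °C) gives the linear 4'-O-prenyl ether F2. Silylation (TBSCl, imidazole, DMF) gives its 2'-O-TBS ether F3. Stirring F3 with magnesium silicate MgSiO3 (Florisil) in toluene moves the prenyl group to the less hindered ortho carbon C-5' and comes back to the route at 9.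

Step 5 (propargyl ether formation with DBU). The risks are a sluggish reaction at the ortho-substituted phenol and opening of ring C through the 4'-phenoxide (para-quinone methide), which would erode the enantiomeric purity. The fallback sets out from 9 and makes no phenoxide and no ether. Condensation with 3-methylbut-2-enal and PhB(OH)2 (catalytic EtCO2H, PhMe, reflux, Dean–Stark) gives the 2-phenyl-4-(2-methylprop-1-enyl)-4H-1,3,2-benzodioxaborin F4. At reflux F4 loses phenylboronic anhydride to give the same ortho-quinone methide 14, which electrocyclises and comes back to the route at 15, skipping 11.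

**Further compounds**

F1 | step 2 | (2S)-5-hydroxy-2-[2-hydroxy-4-(2-methylbut-3-yn-2-yloxy)phenyl]-7-(triisopropylsilyloxy)chroman-4-one | C#CC(C)(C)Oc1ccc([C@@H]2CC(=O)c3c(O)cc(O[Si](C(C)C)(C(C)C)C(C)C)cc3O2)c(O)c1
F2 | step 4 | (2S)-5-hydroxy-2-[2-hydroxy-4-(3-methylbut-2-enyloxy)phenyl]-7-(triisopropylsilyloxy)chroman-4-one | CC(C)=CCOc1ccc([C@@H]2CC(=O)c3c(O)cc(O[Si](C(C)C)(C(C)C)C(C)C)cc3O2)c(O)c1
F3 | step 4 | (2S)-2-[2-(tert-butyldimethylsilyloxy)-4-(3-methylbut-2-enyloxy)phenyl]-5-hydroxy-7-(triisopropylsilyloxy)chroman-4-one | CC(C)=CCOc1ccc([C@@H]2CC(=O)c3c(O)cc(O[Si](C(C)C)(C(C)C)C(C)C)cc3O2)c(O[Si](C)(C)C(C)(C)C)c1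
F4 | step 5 | 2-phenyl-4-(2-methylprop-1-enyl)-4H-1,3,2-benzodioxaborin fused at C-3'/C-4' of 9 (boron on O-4') | CC(C)=CCc1cc([C@@H]2CC(=O)c3c(O)cc(O[Si](C(C)C)(C(C)C)C(C)C)cc3O2)c(O[Si](C)(C)C(C)(C)C)c2c1OB(c1ccccc1)OC2C=C(C)C
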